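(The earlier runs and the new flask come from a simulation from invented constants.)

The vessel is closed and stirred, and it holds a racemate with a reagent, a single-handed free catalyst and a racemization catalyst. A substrate molecule therefore stands at a fork: it reacts in the hand it has, or it changes hand first.

| flask | left-handed substrate | right-handed substrate | reagent | free catalyst | racemization catalyst | remark | time |
|---|---|---|---|---|---|---|---|
| Tuesday's | 23 mM | 23 mM | 2 equiv | 1 mol% | 0.2 mol% | the very flask that is asked about, followed so far |  |
| Thursday's | 23 mM | 23 mM | 4 equiv | 1 mol% | 0.2 mol% | run made earlier |  |
| flask | 23 mM | 23 mM | 2.00 equiv | 1 mol% | 0.2 mol% |  | 2.5 min |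

Tuesday's run (percent of the left-handed substrate and right-handed substrate together charged)

| time / s | left-handed substrate / % | right-handed substrate / % |
|---|---|---|
| 10.0 | 8.4 | 9.5 |
| 20.0 | 5.9 | 6.8 |
| 25.0 | 5.4 | 5.5 |

Thursday's run (percent of the left-handed substrate and right-handed substrate together charged)

| time / min | left-handed substrate / % | right-handed substrate / % |
|---|---|---|
| 0.667 | 0 | 0 |
| 1.33 | 0 | 0 |
| 2.00 | 0.7 | 0.8 |
| 2.50 | 0 | 0.5 |

(readings scatter by 0.5 percentage points)

- free catalyst is single-handed; left-handed substrate and right-handed substrate are mirror images of each other, charged as a racemate, each of them at the stated concentration
- what was read earlier has a scatter of 0.5 percentage points, one standard deviation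
- an excess is the difference of the two amounts in percent of their sum
- an excess is below zero if the other one leads

* part of the left-handed substrate and right-handed substrate charged together that has reacted at 2.5 min
* excess of left-handed product over right-handed product in the product at 2.5 min
* excess of right-handed substrate over left-handed substrate among what is left of the two at 2.5 min

Hands can be counted. If the substrates are charged level and no molecule changes hand, each point by which right-handed substrate leads left-handed substrate in the rest is a point by which left-handed product leads right-handed product. That gives the hand-balance excess, the gap between the substrates divided by the part that has reacted. The flask itself, read on Tuesday, shows 6.8% against 5.9% at 20.0 s, so the hand-balance excess is 1.03%.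

The first objection is scatter: that gap of 0.9 percentage points comes from readings that each scatter by 0.5 points, and at 25.0 s the gap reads 0.1 points. Thursday's run, with 4 equiv of reagent, reads 0.7% and 0.8% at 2.00 min, a gap of 0.1 points.

The second objection touches the balance itself. The balance assumes that hands are kept, yet the racemization catalyst can refill the left-handed substrate from the right-handed one, and level substrates look the same whether the free catalyst is indifferent or a refill hides its preference, the case called dynamic kinetic resolution. Such crossing adds to the product excess, so the reckoning here commits to 1.03% as a lower mark, read with that scatter, and to no upper figure.

The forecast gives 95.5% reacted, a product excess of 1% and a substrate excess of 5%, on the ground that “Selectivity is tiny”.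

The flask gives 94.9% reacted, a product excess of 32.1% and a substrate excess of 0.0465%.

    left-handed substrate + racemization catalyst ⇌ right-handed substrate + racemization catalyst, rate k1*[racemization catalyst]*[left-handed substrate] forward; the back reaction follows from the equilibrium constant (k = 18900 M⁻¹ s⁻¹)
    2 free catalyst → spent catalyst (k = 191 M⁻¹ s⁻¹)
    reagent + free catalyst + left-handed substrate → free catalyst + left-handed product (k = 88300 M⁻² s⁻¹)
    reagent + free catalyst + right-handed substrate → free catalyst + right-handed product (k = 41400 M⁻² s⁻¹)
    reagent ⇌ dormant form (K = 0.100, k = 0.0111 s⁻¹)

As charged, left-handed substrate has a forward half-life of 0.80 s for changing hand, far shorter than the 2.5 min. The flask's product excess stands at 31.2 times the 1.03% from Tuesday's readings, while hand balance on its final figures allows 0.00250%, and the difference means that a net 15.2% of the charge crossed from right-handed to left-handed substrate. A neighbour flask with 0.500 equiv of reagent stands at 25.0% reacted, with a substrate excess of 0%, so its hand balance allows 0%, yet its product excess is 35.1%.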